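Count the reagent.

| setting | south | north | north-east | teal | grey | blue |
|---|---|---|---|---|---|---|
| substrate | 0.80 M | 0.80 M | 0.80 M | 0.80 M | 0.80 M | 0.80 M |
| reagent | 0.46 M | 1.1 M | 2.7 M | 3.00 M | 1.20 M | 0.480 M |
| remark | run made earlier | run made earlier | run made earlier |  |  |  |
| time |  |  |  | 20 d | 20 d | 20 d |

| run | time / d | over-reaction product / % | substrate / % | intermediate B / % | intermediate A / % | target / % |
|---|---|---|---|---|---|---|
| south | 1.25 | 7.2 | 41.4 | 0.9 | 19.8 | 30.5 |
| south | 4.00 | 14.2 | 21.3 | 6.0 | 36.8 | 22.6 |
| south | 6.00 | 17.3 | 14.4 | 8.4 | 42.7 | 15.9 |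
| south | 10.0 | 20.9 | 7.9 | 17.1 | 47.5 | 8.9 |
| south | 15.0 | 22.4 | 3.5 | 22.3 | 48.3 | 3.7 |
| north | 1.04 | 26.5 | 19.7 | 0.2 | 10.9 | 40.2 |
| north | 2.00 | 39.1 | 12.9 | 1.8 | 14.3 | 31.4 |
| north | 4.00 | 50.4 | 9.3 | 3.4 | 18.4 | 19.1 |
| north | 8.00 | 58.4 | 4.6 | 7.3 | 21.4 | 8.0 |
| north | 15.0 | 62.1 | 1.7 | 10.4 | 24.7 | 1.9 |
| north-east | 3.00 | 92.7 | 0 | 0.6 | 4.5 | 1.3 |
| north-east | 6.00 | 93.6 | 1.0 | 1.9 | 3.5 | 0.1 |
| north-east | 8.00 | 95.1 | 0 | 2.1 | 4.7 | 0 |
| north-east | 12.0 | 94.7 | 0 | 1.3 | 3.7 | 0.2 |
| north-east | 15.0 | 94.9 | 0.3 | 1.6 | 3.8 | 0 |

(scatter of a reading: 0.5 percentage points)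

* which of these there is most of at the end, counted by the substrate in it, teal (intermediate B / over-reaction product / target / intermediate A)
* which of these there is most of at the end, counted by the substrate in it, grey (intermediate B / over-reaction product / target / intermediate A)
* which of these there is most of at the end, counted by the substrate in it, blue (intermediate B / over-reaction product / target / intermediate A)
* the largest of these amounts at the end, in percent of the substrate charged, teal
* the largest of these amounts at the end, in percent of the substrate charged, grey
* the largest of these amounts at the end, in percent of the substrate charged, blue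

- the numbers in the tables scatter with a standard deviation of 0.5 percentage points
- candidate steps: substrate -> intermediate A; intermediate A <-> intermediate B; substrate + reagent <-> target; reagent + target -> over-reaction product

Among the candidate steps, substrate and reagent make target, and target and reagent make over-reaction product, so each over-reaction product holds two reagents. We therefore carry one quantity, the crossing charge: twice the substrate charge, 1.60 M of reagent here. Below the crossing, a reagent charge divided by it gives the stoichiometric ceiling on over-reaction product, as a share of the substrate charged. Teal stands above the crossing, so its ceiling is the substrate itself, and north-east, also above, reads 94.9%.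

Grey stands below it, with a ceiling of 75.0%. North, with less reagent, last read 62.1%, and those two numbers make the wide bracket. At 15.0 d, north's over-reaction product and target leave 0.0912 M of reagent free. If grey's extra reagent enters at north's fraction of its ceiling, grey gets 67.7%. If all of it enters, grey gets 69.3%. Each edge carries the scatter of 0.5 percentage points.

Blue's ceiling is 30.0%. Taking over-reaction product at that ceiling, we split the remainder at south's last reading of intermediate B over intermediate A, 0.462, which gives roughly 47.9% of intermediate A.

The forecast gives over-reaction product at 95.8% for teal, over-reaction product at 67% for grey and intermediate A at 50% for blue, of which it says “Blue is reagent-starved”. Its grey number lies inside the wide bracket and just under the tight one.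

Teal gives over-reaction product at 95.2%, and blue gives intermediate A at 47.6%. Grey gives over-reaction product at 68.6%, more than the low edge of the tight bracket and less than its high edge.

    substrate → intermediate A (k = 3.18 × 10⁻⁶ s⁻¹)
    intermediate A ⇌ intermediate B (K = 0.570, k = 8.68 × 10⁻⁷ s⁻¹)
    substrate + reagent ⇌ target (K = 12.0 M⁻¹, k = 2.89 × 10⁻⁵ M⁻¹ s⁻¹)
    reagent + target → over-reaction product (k = 1.50 × 10⁻⁵ M⁻¹ s⁻¹)

Blue ends at 25.2% of over-reaction product, under its ceiling of 30.0%, and intermediate A leads there. Teal, on the other side of the crossing, ends with 3.08% of intermediate A, and the difference in reagent concentration may be called the main reason. With that difference taken away, the reagent put back to the south run's charge, intermediate A stands at 47.6%.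

The numbers in the tables stem from a simulated flask from invented constants; the scatter is artificial.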